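**Assumptions:** Natural (2E,7R,11R)-phytol is bought as the single stereoisomer. The chiral acid of step 2 is made separately from enantiopure BINOL and is not counted as a step. Its sense of induction cannot be predicted with certainty, so the enantiomer that gives 2R in a test run is the one used.

## Retrosynthetic overview

1. Target 4 ⇒ open-chain phytylhydroquinone 3 by breaking O1–C2. This is the reverse of the tocopherol cyclase reaction: protonation of C2′=C3′, then attack of the ortho phenol oxygen, which sets C2.
2. 3 ⇒ 2,5-dimethylhydroquinone 2 + natural phytol 1 by breaking the aryl–C1′ bond, the reverse of the prenyl transfer step. C4′ and C8′ come from the chiral pool.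
3. Ring order: the aromatic ring is bought. The dihydropyran ring is the only ring formed, in the last step, with C2 set by a chiral Brønsted acid rather than by the substrate.

## Route

Step 1
Reactants: 1 (2E,7R,11R)-phytol; 2 2,5-dimethylbenzene-1,4-diol
Product: 3 2,5-dimethyl-3-[(2E,7R,11R)-3,7,11,15-tetramethylhexadec-2-en-1-yl]benzene-1,4-diol
Conditions: 2 (3 equiv), BF3·OEt2 (0.3 equiv), dry 1,4-dioxane, 20 °C, Ar, dark, 1 added over 2 h, then 12 h; degassed aqueous work-up; flash chromatography under Ar (degassed hexane/EtOAc) to remove excess 2, bis-phytyl product and any chroman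
Reagents that add atoms: none
Why: Friedel–Crafts allylation, in which BF3 ionises the allylic alcohol and the allyl cation attacks through its primary terminus at the only free, OH-activated ring position (the two are equivalent by symmetry), while dioxane tempers the acid so that the trisubstituted alkene is not protonated and the product stays open-chain, excess 2 suppresses double alkylation, and no stereocentre is formed or touched (C7 and C11 of the chain are remote).

Step 2
Reactants: 3 2,5-dimethyl-3-[(2E,7R,11R)-3,7,11,15-tetramethylhexadec-2-en-1-yl]benzene-1,4-diol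
Product: 4 (2R,4′R,8′R)-β-tocopherol
Conditions: imidodiphosphorimidate acid HN[P(=NSO2CF3)(O2Ar*)]2 (5 mol %, enantiomer chosen for 2R; O2Ar* = 3,3′-bis[3,5-bis(trifluoromethyl)phenyl]-1,1′-binaphthalene-2,2′-diolate), cyclohexane (0.05 M), 5 Å molecular sieves, 40 °C, Ar, 48 h; then preparative HPLC on cellulose tris(3,5-dimethylphenylcarbamate) to remove residual 2S epimer
Reagents that add atoms: none
Why: Proposed new method: the confined, strongly acidic chiral N–H acid protonates C2′ of the trisubstituted alkene in the Markovnikov sense while its basic sulfonyl/phosphoryl site holds the ortho phenolic O–H, so the phenol oxygen closes the 6-endo ring onto the tertiary C3′ centre inside the chiral pocket (tight ion pair or concerted asynchronous addition), and the pocket distinguishes the methyl group from the long chain and so sets C2 as R under catalyst control with the remote C4′ and C8′ centres untouched; the closest known reaction types are the imidodiphosphorimidate-catalysed asymmetric intramolecular Markovnikov hydroalkoxylation of unactivated alkenols and the tocopherol cyclase chromanol cyclisation, and the step is an isomerisation with no co-product.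

## Compound list

1 | (2E,7R,11R)-phytol, (2E,7R,11R)-3,7,11,15-tetramethylhexadec-2-en-1-ol | OC/C=C(\C)CCC[C@H](C)CCC[C@H](C)CCCC(C)C | starting material
2 | 2,5-dimethylbenzene-1,4-diol (2,5-dimethylhydroquinone) | Cc1cc(O)c(C)cc1O | starting material
3 | 2,5-dimethyl-3-[(2E,7R,11R)-3,7,11,15-tetramethylhexadec-2-en-1-yl]benzene-1,4-diol | Cc1cc(O)c(C)c(C/C=C(\C)CCC[C@H](C)CCC[C@H](C)CCCC(C)C)c1O | intermediate
4 | (2R,4′R,8′R)-β-tocopherol, (2R)-2,5,8-trimethyl-2-[(4R,8R)-4,8,12-trimethyltridecyl]-3,4-dihydro-2H-chromen-6-ol | Cc1cc(O)c(C)c2c1O[C@](C)(CCC[C@H](C)CCC[C@H](C)CCCC(C)C)CC2 | target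

## Step count and risks

Total step count: 2
Longest linear sequence: 2 steps (1 or 2 → 3 → 4)

The route has only two steps, so both are ranked and there is no third.

**Most likely to fail: step 2.** The acid may not distinguish methyl from chain well enough, an unselective background protonation may compete, and 3 is easily oxidised to the quinone. Fallback, from 3 back to 4: give up catalyst control and separate the epimers. 3 is cyclised without selectivity (p-TsOH·H2O 10 mol %, toluene, 60 °C, Ar) to (2RS,4′R,8′R)-β-tocopherol F1, the roughly 1:1 mixture of the two C2 epimers. Preparative HPLC on cellulose tris(3,5-dimethylphenylcarbamate) resolves this into 4 and (2S,4′R,8′R)-β-tocopherol F2, which is discarded. The maximum yield is 50 %, but C2 purity no longer depends on the catalyst.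

**Second: step 1.** Risks are over-reaction to chroman (which would be unselective at C2 and identical in constitution with 4), double alkylation, partial loss of E geometry through the allyl cation, and a modest yield. Fallback, from 2 and 1 back to 3: replace the cationic alkylation by an organometallic coupling that cannot scramble the alkene or close the ring.
- 2 is protected (NaH, chloromethyl methyl ether, DMF, 0 °C) as 1,4-bis(methoxymethoxy)-2,5-dimethylbenzene F3.
- 1 is converted (PBr3, Et2O, −10 °C) into (2E,7R,11R)-phytyl bromide F4.
- F3 is ortho-lithiated (n-BuLi, TMEDA, THF, 0 °C) to [2,5-bis(methoxymethoxy)-3,6-dimethylphenyl]lithium F5.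
- F5 with CuBr·SMe2 (10 mol %) and F4 at −40 °C couples at the primary carbon with retention of the E geometry to give 1,4-bis(methoxymethoxy)-2,5-dimethyl-3-[(2E,7R,11R)-3,7,11,15-tetramethylhexadec-2-en-1-yl]benzene F6.
- Acetal exchange (0.1 M HCl in MeOH, 20 °C, Ar) removes both protecting groups and returns 3.

## Further compounds

F1 | step 2 | (2RS,4′R,8′R)-β-tocopherol, mixture of both C2 epimers | Cc1cc(O)c(C)c2c1OC(C)(CCC[C@H](C)CCC[C@H](C)CCCC(C)C)CC2
F2 | step 2 | (2S,4′R,8′R)-β-tocopherol | Cc1cc(O)c(C)c2c1O[C@@](C)(CCC[C@H](C)CCC[C@H](C)CCCC(C)C)CC2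
F3 | step 1 | 1,4-bis(methoxymethoxy)-2,5-dimethylbenzene | COCOc1cc(C)c(OCOC)cc1C
F4 | step 1 | (2E,7R,11R)-phytyl bromide, (2E,7R,11R)-1-bromo-3,7,11,15-tetramethylhexadec-2-ene | BrC/C=C(\C)CCC[C@H](C)CCC[C@H](C)CCCC(C)C
F5 | step 1 | [2,5-bis(methoxymethoxy)-3,6-dimethylphenyl]lithium | COCOc1cc(C)c(OCOC)c([Li])c1C
F6 | step 1 | 1,4-bis(methoxymethoxy)-2,5-dimethyl-3-[(2E,7R,11R)-3,7,11,15-tetramethylhexadec-2-en-1-yl]benzene | COCOc1cc(C)c(OCOC)c(C/C=C(\C)CCC[C@H](C)CCC[C@H](C)CCCC(C)C)c1C
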